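(The runs were generated by integration on assumed constants, noise included.)

If I follow one molecule of J, it stands at a fork: it meets X and becomes Q, or it passes alone into Z; a J that returns to L I count as coming back to this fork later. Its chance of becoming Q is the capture rate over the sum of the two rates, and the ratio of those two rates is a selectivity factor.

the same everywhere: E 0.67 M

| charge | D | remark | time |
|---|---|---|---|
| Wednesday's | 0.74 equiv | run made earlier |  |
| Tuesday's | 1.4 equiv | run made earlier |  |
| Friday's | 3.6 equiv | run made earlier |  |
| autumn | 0.700 equiv |  | 3.0 h |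
| spring | 1.05 equiv |  | 3.0 h |
| dusk | 2.10 equiv |  | 3.0 h |
| midnight | 3.20 equiv |  | 3.0 h |
| winter | 1.60 equiv |  | 3.0 h |

| run | time / min | Q / % | E / % |
|---|---|---|---|
| Wednesday's | 20.0 | 0 | 30 |
| Wednesday's | 40.0 | 2 | 0 |
| Wednesday's | 50.0 | 4 | 2 |
| Wednesday's | 80.0 | 4 | 0 |
| Wednesday's | 90.0 | 8 | 2 |
| Tuesday's | 8.00 | 2 | 68 |
| Tuesday's | 15.0 | 1 | 40 |
| Tuesday's | 25.0 | 1 | 20 |
| Tuesday's | 50.0 | 7 | 0 |
| Tuesday's | 90.0 | 11 | 1 |
| Friday's | 8.00 | 0 | 63 |
| Friday's | 15.0 | 1 | 41 |
| Friday's | 25.0 | 4 | 18 |
| Friday's | 50.0 | 13 | 4 |
| Friday's | 90.0 | 21 | 1 |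

(standard deviation of a reading: 1.5 percentage points)

1. ranking by amount of Q, in percent of the E charged, from high to low, at 3.0 h (autumn / spring / dusk / midnight / winter)
2. the same order at 25 h (autumn / spring / dusk / midnight / winter)
3. the amount of Q, in percent of the E charged of the flask you put first, at 3.0 h
4. the amount of Q, in percent of the E charged of the flask you put last, at 3.0 h

- given per volume of solution although it is solid: E
- what may be going on: L <-> G; J -> Z; D -> X; J + X -> Q; L <-> J; E <-> L
- at the start none of E is in solution
- what has only dissolved of E counts as not reacted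

1. I first ask whether D changes the supply of J. At 25.0 min, E stands at 20% in Tuesday's run and 18% in Friday's, alike within the scatter of 1.5 percentage points. So I take the supply as the same and let D act at the fork.

2. X comes from D, so I let cX follow the equivalents of D. The chance then becomes eq/(eq + b), where b is the half-capture loading, the equivalents of D at which a J has even chances of Q and Z, taken as one average value up to the reading because cX changes as D turns into X.

3. From Wednesday's and Friday's Q at 90.0 min, which is 8% and 21%, Q grows less than D, and the rule gives as a reading the half-capture loading b = 2.61.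

4. The same two runs at 50.0 min, which are separate readings, give 5.02, so the two ways part. Which one cheats? Wednesday's 4% raised by the scatter of 1.5 points turns the second value into 1.96, below the first. The parting therefore lies within the scatter, and I keep the later value, whose Wednesday reading is twice the earlier one.

5. I commit to a ranking by D at both times, and with this b I reckon Q in midnight over Q in autumn at 3.0 h as a ratio of 2.60. The rule gives this ratio but no height.

6. The forecast says midnight > dusk > winter > spring > autumn at 3.0 h and midnight > dusk > winter > spring > autumn at 25 h, with 33% for midnight and 13% for autumn at 3.0 h, a ratio of 2.54. Its ground: “More D always favours capture over the leak”.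

The flasks give midnight > dusk > winter > spring > autumn at 3.0 h and midnight > dusk > winter > spring > autumn at 25 h, with 35.2% for midnight and 13.5% for autumn at 3.0 h, so the forecast held.

    L ⇌ G (K = 0.580, k = 3.00 × 10⁻⁴ s⁻¹)
    J → Z (k = 0.00120 s⁻¹)
    D → X (k = 2.90 × 10⁻⁴ s⁻¹)
    J + X → Q (k = 0.00130 M⁻¹ s⁻¹)
    L ⇌ J (K = 0.780, k = 1.60 × 10⁻⁴ s⁻¹)
    E ⇌ L, rate k6*(cs6 - [L]) while solid is left; crystals form when [L] > cs6 (solubility = 0.600 M, k = 0.00110 s⁻¹)

The ratio of Q in midnight to Q in autumn at 3.0 h is 2.61, against my 2.60, which rests on a b read from scattered readings. Winter, reckoned from autumn through b, comes to 24.3%, and the flask gives 24.4%. In autumn at 3.00 h, J passes into Z 2.6 times as fast as J and X pass into Q. In midnight at that time cX is 1.81 M against 0.358 M in autumn, and capture runs 1.97 times as fast as the passing into Z.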